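**Retrosynthetic overview**

- Ring C is closed by the C4–C4a bond: intramolecular Friedel–Crafts acylation of ring A by the carboxyl carbon of a (3S)-3-aryl-3-(aryloxy)propanoic acid (as its mixed trifluoroacetic anhydride), followed only by removal of three silyl groups.
- Enabling feature: C4a of ring A lies ortho to O1 and O5 and para to O7 (phloroglucinol pattern), so it should be acylated without a Lewis acid; C8, the other carbon ortho to O1, already carries its prenyl group, so only C4a can close the six-membered ring.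
- The acid is cut back to a branched allyl aryl ether (hydroboration, oxidation). Its O1–C2 bond and the C2 stereocentre come from one asymmetric allylic etherification ([Ir(cod)Cl]2 with a chiral phosphoramidite) that joins the ring A phenol with the ring B cinnamyl carbonate.
- Each prenyl group is put in before the union by the same two moves, O-(1,1-dimethylallyl)ation with Pd(PPh3)4 and aromatic Claisen rearrangement: on isovanillin (to C2') and on symmetric 3,5-bis(silyloxy)phenol (to C8).
- Ring order: rings A and B are bought as arenes (phloroglucinol, isovanillin); ring C is the only ring made, in step 13.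

Key step: step 13

Assumption: in step 10 the (Sa,S,S) enantiomer of the ligand is taken to give the (S)-ether; should the sense of induction be the reverse, the mirror-image ligand is used.

Abbreviations: prenyl = 3-methylbut-2-en-1-yl; TIPS = triisopropylsilyl; ArB = 4-methoxy-2-prenyl-3-(TIPS-oxy)phenyl (ring B, bonded through C1'); ArA = 2-prenyl-3,5-bis(TIPS-oxy)phenyl (ring A, bonded through the carbon that becomes C8a); L = O,O'-(1,1'-binaphthalene-2,2'-diyl) N,N-bis(1-phenylethyl)phosphoramidite. tert-Butyl (2-methylbut-3-en-2-yl) carbonate is taken as a purchased reagent.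

**Route**

Step 1
Reactants: 1 isovanillin (3-hydroxy-4-methoxybenzaldehyde)
Product: 2 4-methoxy-3-[(2-methylbut-3-en-2-yl)oxy]benzaldehyde
Conditions: tert-butyl (2-methylbut-3-en-2-yl) carbonate (1.5 equiv), Pd(PPh3)4 (2 mol%), THF, 0 °C
Reagents that add atoms: tert-butyl (2-methylbut-3-en-2-yl) carbonate, CC(C)(C)OC(=O)OC(C)(C)C=C
Why: Decarboxylative Tsuji–Trost O-allylation, in which Pd(PPh3)4 ionizes the tertiary carbonate, the tert-butoxide released deprotonates the phenol, and the phenoxide should attack the more substituted allyl terminus under kinetic control at low temperature.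

Step 2
Reactants: 2 4-methoxy-3-[(2-methylbut-3-en-2-yl)oxy]benzaldehyde
Product: 4 3-hydroxy-4-methoxy-2-prenylbenzaldehyde, via Claisen dienone 3 (not isolated)
Conditions: PhNEt2, 130 °C
Reagents that add atoms: none
Why: Aromatic Claisen rearrangement, whose [3,3] shift can only reach C2 (the other ortho carbon carries the methoxy group), turns the 1,1-dimethylallyl ether into a C-bound prenyl group and is completed by tautomerization of dienone 3; the amine solvent suppresses acid-induced chroman formation.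

Step 3
Reactants: 4 3-hydroxy-4-methoxy-2-prenylbenzaldehyde
Product: 5 4-methoxy-2-prenyl-3-(TIPS-oxy)benzaldehyde (ArB–CHO)
Conditions: TIPSOTf, 2,6-lutidine, CH2Cl2, 0 °C
Reagents that add atoms: triisopropylsilyl trifluoromethanesulfonate, CC(C)[Si](OS(=O)(=O)C(F)(F)F)(C(C)C)C(C)C
Why: Silyl ether formation with the reactive silyl triflate, chosen because the phenol is flanked by the prenyl and methoxy groups; the bulky silyl ether should survive the base, hydride, borane and weak acid used later.

Step 4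
Reactants: 5 4-methoxy-2-prenyl-3-(TIPS-oxy)benzaldehyde
Product: 6 ethyl (2E)-3-ArB-prop-2-enoate
Conditions: triethyl phosphonoacetate, NaH, THF, 0 °C → rt
Reagents that add atoms: triethyl phosphonoacetate, CCOC(=O)CP(=O)(OCC)OCC
Why: Horner–Wadsworth–Emmons olefination of an aromatic aldehyde with a stabilized phosphonate anion, which should give the (E)-enoate.

Step 5
Reactants: 6 ethyl (2E)-3-ArB-prop-2-enoate
Product: 7 (2E)-3-ArB-prop-2-en-1-ol
Conditions: i-Bu2AlH (2.2 equiv), CH2Cl2, −78 → 0 °C; aqueous potassium sodium tartrate work-up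
Reagents that add atoms: none
Why: 1,2-Reduction of the α,β-unsaturated ester with i-Bu2AlH gives the allylic alcohol and leaves the silyl ether and the alkenes alone.

Step 6
Reactants: 7 (2E)-3-ArB-prop-2-en-1-ol
Product: 8 methyl (2E)-3-ArB-prop-2-en-1-yl carbonate
Conditions: ClCO2Me, pyridine, CH2Cl2, 0 °C
Reagents that add atoms: methyl chloroformate, COC(=O)Cl
Why: O-Acylation of the alcohol with a chloroformate gives the allylic methyl carbonate, the usual leaving group for the allylic substitution of step 10.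

Step 7
Reactants: 9 phloroglucinol (benzene-1,3,5-triol)
Product: 10 3,5-bis(TIPS-oxy)phenol
Conditions: TIPSCl (2.05 equiv), imidazole, DMF, 0 °C → rt
Reagents that add atoms: triisopropylsilyl chloride, CC(C)[Si](Cl)(C(C)C)C(C)C
Why: Statistical silylation of the threefold-symmetric triol with two equivalents of a bulky chlorosilane, from which the bis-ether should be the main product and is separated from mono- and tris-ether by chromatography.

Step 8
Reactants: 10 3,5-bis(TIPS-oxy)phenol
Product: 11 1-[(2-methylbut-3-en-2-yl)oxy]-3,5-bis(TIPS-oxy)benzene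
Conditions: tert-butyl (2-methylbut-3-en-2-yl) carbonate (1.5 equiv), Pd(PPh3)4 (2 mol%), THF, 0 °C
Reagents that add atoms: tert-butyl (2-methylbut-3-en-2-yl) carbonate, CC(C)(C)OC(=O)OC(C)(C)C=C
Why: Decarboxylative Tsuji–Trost O-allylation as in step 1; the silyloxy groups shield the ring carbons, so the phenoxide should react through oxygen at the tertiary allyl terminus.

Step 9
Reactants: 11 1-[(2-methylbut-3-en-2-yl)oxy]-3,5-bis(TIPS-oxy)benzene
Product: 13 2-prenyl-3,5-bis(TIPS-oxy)phenol (ArA–OH), via Claisen dienone 12 (not isolated)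
Conditions: PhNEt2, 120 °C
Reagents that add atoms: none
Why: Aromatic Claisen rearrangement in which the two ortho carbons of 11 are equivalent, so a single prenylphenol should result, with the freed hydroxyl next to the new prenyl group as needed for O1 and C8.

Step 10
Reactants: 13 2-prenyl-3,5-bis(TIPS-oxy)phenol; 8 methyl (2E)-3-ArB-prop-2-en-1-yl carbonate
Product: 15 (1S)-1-ArB-1-(ArA-oxy)prop-2-ene, via lithium aryloxide 14 (not isolated)
Conditions: n-BuLi (1.0 equiv), THF, 0 °C; then 8 (1.1 equiv), [Ir(cod)Cl]2 (2 mol%), (Sa,S,S)-L (4 mol%), THF, rt → 50 °C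
Reagents that add atoms: none
Why: Iridium-catalysed asymmetric allylic etherification, in which the catalyst formed from [Ir(cod)Cl]2 and L ionizes the carbonate and delivers the hard lithium aryloxide through oxygen to the aryl-bearing allyl terminus; the chiral ligand fixes the face and so sets C2 as (S), and the silyloxy groups beside the ring carbons of 14 disfavour C-allylation.

Step 11
Reactants: 15 (1S)-1-ArB-1-(ArA-oxy)prop-2-ene
Product: 17 (3S)-3-ArB-3-(ArA-oxy)propan-1-ol, via alkylborane 16 (not isolated)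
Conditions: 9-borabicyclo[3.3.1]nonane (1.5 equiv), THF, 0 °C → rt; then 30% H2O2, 3 M aq. NaOAc, 0 °C → rt
Reagents that add atoms: hydrogen peroxide, OO
Why: Hydroboration–oxidation, in which the borane adds to the monosubstituted alkene far faster than to the two trisubstituted prenyl alkenes and places boron on the terminal carbon, and buffered peroxide oxidation gives the primary alcohol with C2 untouched.

Step 12
Reactants: 17 (3S)-3-ArB-3-(ArA-oxy)propan-1-ol
Product: 19 (3S)-3-ArB-3-(ArA-oxy)propanoic acid, via aldehyde 18 (not isolated)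
Conditions: TEMPO (0.2 equiv), PhI(OAc)2 (2.5 equiv), MeCN/CH2Cl2/H2O, rt
Reagents that add atoms: water, O
Why: TEMPO-catalysed oxidation with PhI(OAc)2 as terminal oxidant takes the primary alcohol through aldehyde 18 and its hydrate to the acid in a weakly acidic medium, in which the β-aryloxy aldehyde should not eliminate the aryloxide.

Step 13
Reactants: 19 (3S)-3-ArB-3-(ArA-oxy)propanoic acid
Product: 21 (2S)-2-ArB-8-prenyl-5,7-bis(TIPS-oxy)-2,3-dihydro-4H-chromen-4-one, via mixed anhydride 20 (not isolated)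
Conditions: (CF3CO)2O (1.3 equiv), CH2Cl2 (0.02 M), 0 °C → rt
Reagents that add atoms: none
Why: The acid and trifluoroacetic anhydride form mixed anhydride 20, whose activated acyl carbon C4 is attacked by C4a of ring A, and loss of the C4a proton restores the arene. The closest known reaction type is the intramolecular Friedel–Crafts acylation of 3-aryloxypropanoic acids to chroman-4-ones through mixed trifluoroacetic anhydrides, which on a ring carrying three oxygen donors should need no Lewis acid. Ring C is closed in the 6-exo-trig mode, the ring carbon C4a attacking the carbonyl carbon whose C=O bond stays outside the new ring. No stereocentre is formed: C2 was set in step 10 and no bond to it is made or broken here. The step needs site selectivity, which the substrate secures because C4a is the only ring A carbon that can reach the acyl group through a six-membered transition state (C8 is blocked by prenyl, C6 is out of reach) and is activated by O1, O5 and O7, whereas attack on C6' of ring B would need a five-membered closure at a carbon activated by one twisted silyloxy group only. It also needs restraint toward the p-methoxybenzylic C2–O1 bond and the prenyl alkenes, which the low acid strength, high dilution and low temperature should provide.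

Step 14
Reactants: 21 (2S)-2-ArB-8-prenyl-5,7-bis(TIPS-oxy)-2,3-dihydro-4H-chromen-4-one
Product: 22 (2S)-5,7-dihydroxy-2-(3-hydroxy-4-methoxy-2-prenylphenyl)-8-prenyl-2,3-dihydro-4H-chromen-4-one (CNP0115880.1)
Conditions: Bu4NF (3.5 equiv), AcOH (3.5 equiv), THF, 0 °C
Reagents that add atoms: none
Why: Fluoride-induced cleavage of the three aryl silyl ethers, with acetic acid buffering the phenoxides so that base-induced opening of the flavanone to the chalcone, and with it loss of configuration at C2, should not occur.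

**Compound list**

1 | isovanillin (3-hydroxy-4-methoxybenzaldehyde) | COc1ccc(C=O)cc1O | starting material
2 | 4-methoxy-3-[(2-methylbut-3-en-2-yl)oxy]benzaldehyde | COc1ccc(C=O)cc1OC(C)(C)C=C | intermediate
3 | Claisen dienone: 4-methoxy-6-prenyl-5-oxocyclohexa-1,3-diene-1-carbaldehyde (racemic at C6) | COC1=CC=C(C=O)C(CC=C(C)C)C1=O | intermediate
4 | 3-hydroxy-4-methoxy-2-prenylbenzaldehyde | COc1ccc(C=O)c(CC=C(C)C)c1O | intermediate
5 | 4-methoxy-2-prenyl-3-(TIPS-oxy)benzaldehyde | COc1ccc(C=O)c(CC=C(C)C)c1O[Si](C(C)C)(C(C)C)C(C)C | intermediate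
6 | ethyl (2E)-3-ArB-prop-2-enoate | CCOC(=O)/C=C/c1ccc(OC)c(O[Si](C(C)C)(C(C)C)C(C)C)c1CC=C(C)C | intermediate
7 | (2E)-3-ArB-prop-2-en-1-ol | OC/C=C/c1ccc(OC)c(O[Si](C(C)C)(C(C)C)C(C)C)c1CC=C(C)C | intermediate
8 | methyl (2E)-3-ArB-prop-2-en-1-yl carbonate | COC(=O)OC/C=C/c1ccc(OC)c(O[Si](C(C)C)(C(C)C)C(C)C)c1CC=C(C)C | intermediate
9 | phloroglucinol (benzene-1,3,5-triol) | Oc1cc(O)cc(O)c1 | starting material
10 | 3,5-bis(TIPS-oxy)phenol | Oc1cc(O[Si](C(C)C)(C(C)C)C(C)C)cc(O[Si](C(C)C)(C(C)C)C(C)C)c1 | intermediate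
11 | 1-[(2-methylbut-3-en-2-yl)oxy]-3,5-bis(TIPS-oxy)benzene | C=CC(C)(C)Oc1cc(O[Si](C(C)C)(C(C)C)C(C)C)cc(O[Si](C(C)C)(C(C)C)C(C)C)c1 | intermediate
12 | Claisen dienone: 6-prenyl-3,5-bis(TIPS-oxy)cyclohexa-2,4-dien-1-one (racemic at C6) | O=C1C=C(O[Si](C(C)C)(C(C)C)C(C)C)C=C(O[Si](C(C)C)(C(C)C)C(C)C)C1CC=C(C)C | intermediate
13 | 2-prenyl-3,5-bis(TIPS-oxy)phenol (ArA–OH) | Oc1cc(O[Si](C(C)C)(C(C)C)C(C)C)cc(O[Si](C(C)C)(C(C)C)C(C)C)c1CC=C(C)C | intermediate
14 | lithium 2-prenyl-3,5-bis(TIPS-oxy)phenoxide | [Li+].[O-]c1cc(O[Si](C(C)C)(C(C)C)C(C)C)cc(O[Si](C(C)C)(C(C)C)C(C)C)c1CC=C(C)C | intermediate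
15 | (1S)-1-ArB-1-(ArA-oxy)prop-2-ene | C=C[C@H](Oc1cc(O[Si](C(C)C)(C(C)C)C(C)C)cc(O[Si](C(C)C)(C(C)C)C(C)C)c1CC=C(C)C)c1ccc(OC)c(O[Si](C(C)C)(C(C)C)C(C)C)c1CC=C(C)C | intermediate
16 | 9-[(3S)-3-ArB-3-(ArA-oxy)propyl]-9-borabicyclo[3.3.1]nonane | C1CCC2CCCC1B2CC[C@H](Oc1cc(O[Si](C(C)C)(C(C)C)C(C)C)cc(O[Si](C(C)C)(C(C)C)C(C)C)c1CC=C(C)C)c1ccc(OC)c(O[Si](C(C)C)(C(C)C)C(C)C)c1CC=C(C)C | intermediate
17 | (3S)-3-ArB-3-(ArA-oxy)propan-1-ol | OCC[C@H](Oc1cc(O[Si](C(C)C)(C(C)C)C(C)C)cc(O[Si](C(C)C)(C(C)C)C(C)C)c1CC=C(C)C)c1ccc(OC)c(O[Si](C(C)C)(C(C)C)C(C)C)c1CC=C(C)C | intermediate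
18 | (3S)-3-ArB-3-(ArA-oxy)propanal | O=CC[C@H](Oc1cc(O[Si](C(C)C)(C(C)C)C(C)C)cc(O[Si](C(C)C)(C(C)C)C(C)C)c1CC=C(C)C)c1ccc(OC)c(O[Si](C(C)C)(C(C)C)C(C)C)c1CC=C(C)C | intermediate
19 | (3S)-3-ArB-3-(ArA-oxy)propanoic acid | OC(=O)C[C@H](Oc1cc(O[Si](C(C)C)(C(C)C)C(C)C)cc(O[Si](C(C)C)(C(C)C)C(C)C)c1CC=C(C)C)c1ccc(OC)c(O[Si](C(C)C)(C(C)C)C(C)C)c1CC=C(C)C | intermediate
20 | (3S)-3-ArB-3-(ArA-oxy)propanoic trifluoroacetic anhydride | O=C(C[C@H](Oc1cc(O[Si](C(C)C)(C(C)C)C(C)C)cc(O[Si](C(C)C)(C(C)C)C(C)C)c1CC=C(C)C)c1ccc(OC)c(O[Si](C(C)C)(C(C)C)C(C)C)c1CC=C(C)C)OC(=O)C(F)(F)F | intermediate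
21 | (2S)-2-ArB-8-prenyl-5,7-bis(TIPS-oxy)-2,3-dihydro-4H-chromen-4-one | COc1ccc([C@@H]2CC(=O)c3c(O[Si](C(C)C)(C(C)C)C(C)C)cc(O[Si](C(C)C)(C(C)C)C(C)C)c(CC=C(C)C)c3O2)c(CC=C(C)C)c1O[Si](C(C)C)(C(C)C)C(C)C | intermediate
22 | (2S)-5,7-dihydroxy-2-(3-hydroxy-4-methoxy-2-prenylphenyl)-8-prenyl-2,3-dihydro-4H-chromen-4-one (CNP0115880.1) | COc1ccc([C@@H]2CC(=O)c3c(O)cc(O)c(CC=C(C)C)c3O2)c(CC=C(C)C)c1O | target

**Step count and risks**

Total step count: 14. Longest linear sequence: 11 steps (steps 1–6 and 10–14).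

Steps most likely to fail:

Step 10. What may go wrong: attack of the aryloxide at the unsubstituted allyl terminus or through a ring carbon, incomplete facial control with the ortho-substituted, electron-rich cinnamyl partner, and slow re-ionization of the product that erodes its configuration. The fallback sets out from aldehyde 5, uses phenol 13 and comes back at acid 19. Roskamp homologation of 5 (ethyl diazoacetate, SnCl2, CH2Cl2) gives ethyl 3-ArB-3-oxopropanoate F1. Noyori asymmetric transfer hydrogenation (RuCl[(R,R)-TsDPEN](p-cymene), HCO2H/Et3N) should give ethyl (3R)-3-hydroxy-3-ArB-propanoate F2. Mitsunobu etherification with 13 (PPh3, diisopropyl azodicarboxylate, toluene, −20 °C, kept cold to hold back ionization of the benzylic oxyphosphonium ion) inverts the carbinol carbon and gives ethyl (3S)-3-ArB-3-(ArA-oxy)propanoate F3. Saponification (LiOH, THF/H2O, 0 °C) gives 19.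

Step 13. What may go wrong: acid-induced heterolysis of the p-methoxybenzylic C2–O1 bond with loss of configuration or of the aryloxy group, addition of acid to a prenyl alkene with closure onto the neighbouring oxygen, and a ring closure that is too slow at this acid strength. The fallback sets out from 19 and comes back at 21; it replaces the acid-releasing mixed anhydride by a buffered Vilsmeier–Haack-type closure of a tertiary amide. Amide coupling of 19 (Me2NH·HCl, EDC·HCl, HOBt, i-Pr2NEt, CH2Cl2) gives (3S)-N,N-dimethyl-3-ArB-3-(ArA-oxy)propanamide F4. Activation with Tf2O and 2-chloropyridine (CH2Cl2, −78 → 0 °C) lets C4a attack the O-triflyl iminium carbon and gives the cyclic iminium salt (2S)-[2-ArB-8-prenyl-5,7-bis(TIPS-oxy)-2,3-dihydro-4H-chromen-4-ylidene]dimethylammonium trifluoromethanesulfonate F5, which is hydrolysed on aqueous NaHCO3 work-up to 21.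

Step 9. What may go wrong: thermal loss of the tertiary allyl group as isoprene before it rearranges, and closure of the ortho-prenylphenol to a 2,2-dimethylchroman at the temperature needed. The fallback sets out from phloroglucinol 9 and comes back at 13. Direct C-prenylation of 9 (1-bromo-3-methylbut-2-ene, DBU, THF, rt) gives 2-prenylbenzene-1,3,5-triol F6. Silylation with two equivalents of TIPSCl and imidazole (DMF, 0 °C) should take the unhindered hydroxyl para to the prenyl group and one of the two equivalent flanking hydroxyls, which gives 13.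

Further compounds
F1 | step 10 | ethyl 3-ArB-3-oxopropanoate | CCOC(=O)CC(=O)c1ccc(OC)c(O[Si](C(C)C)(C(C)C)C(C)C)c1CC=C(C)C
F2 | step 10 | ethyl (3R)-3-hydroxy-3-ArB-propanoate | CCOC(=O)C[C@@H](O)c1ccc(OC)c(O[Si](C(C)C)(C(C)C)C(C)C)c1CC=C(C)C
F3 | step 10 | ethyl (3S)-3-ArB-3-(ArA-oxy)propanoate | CCOC(=O)C[C@H](Oc1cc(O[Si](C(C)C)(C(C)C)C(C)C)cc(O[Si](C(C)C)(C(C)C)C(C)C)c1CC=C(C)C)c1ccc(OC)c(O[Si](C(C)C)(C(C)C)C(C)C)c1CC=C(C)C
F4 | step 13 | (3S)-N,N-dimethyl-3-ArB-3-(ArA-oxy)propanamide | CN(C)C(=O)C[C@H](Oc1cc(O[Si](C(C)C)(C(C)C)C(C)C)cc(O[Si](C(C)C)(C(C)C)C(C)C)c1CC=C(C)C)c1ccc(OC)c(O[Si](C(C)C)(C(C)C)C(C)C)c1CC=C(C)C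
F5 | step 13 | (2S)-[2-ArB-8-prenyl-5,7-bis(TIPS-oxy)-2,3-dihydro-4H-chromen-4-ylidene]dimethylammonium trifluoromethanesulfonate | COc1ccc([C@@H]2CC(=[N+](C)C)c3c(O[Si](C(C)C)(C(C)C)C(C)C)cc(O[Si](C(C)C)(C(C)C)C(C)C)c(CC=C(C)C)c3O2)c(CC=C(C)C)c1O[Si](C(C)C)(C(C)C)C(C)C.[O-]S(=O)(=O)C(F)(F)F
F6 | step 9 | 2-prenylbenzene-1,3,5-triol | Oc1cc(O)c(CC=C(C)C)c(O)c1
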